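**Plan**

- Numbering: the dienone ring is C1(=O), C2H=C3H, C4(=C7), C5H=C6H. C7 also carries a 4-hydroxyphenyl ring and the central benzene ring. On that central ring, C7 is flanked by the 2',4'-dihydroxyphenyl ring and the arylethynyl group.
- Enabling feature: C7 is a latent carbenium ion (the fuchsone is a deprotonated hydroxytrityl cation). The dienone ring has four unsubstituted CH groups with O para to C4, and the 2'-OH can bind C7 in a six-membered pyran. The cuts are therefore C2–C3 and C4–C5: C3/C4 come from an ethynyl group on C7, C5–C6–C1(O)–C2 from Danishefsky's diene, and the leaving group at C7 is the 2'-oxygen of a 6H-benzo[c]chromene.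
- Further cuts: C7–C≡ (acetylide to ketone), C7–aryl (aryllithium to lactone), aryl–C≡ (Sonogashira), the biaryl bond plus lactone C–O (Hurtley reaction with unfunctionalised resorcinol), and C7–central ring (lithiation/carboxylation).
- Forward ring order: the four benzene rings are bought. A temporary pyranone is closed in step 3, opened in step 7, re-closed as a pyran in step 8 and opened for good in step 9. In step 9 the dienone ring is closed as the last ring of the skeleton.
- Stereochemistry: the target has no stereocentre, no E/Z element at C4=C7 (the C3 and C5 sides are identical) and no fixed axis. C6 of chromene 17 and the C–OMe centre of 19 are racemic and are erased.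

Key step: step 9

Remark: the two para-oxygenated rings on C7 exchange roles by a degenerate proton shift. The target is taken as the open quinone methide drawn, and reversible addition of the 2'-OH to C7 (ring–chain tautomerism) is regarded as the same substance.
Abbreviations: TIPS = triisopropylsilyl; TIPSO = triisopropylsilyloxy.

**Step 1**
Reactants: 1 (4-bromo-2-chlorophenyl)methanol
Product: 2 [(4-bromo-2-chlorobenzyl)oxy]triisopropylsilane
Conditions: TIPSCl, imidazole, DMF, rt
Reagents that add atoms: triisopropylsilyl chloride, CC(C)[Si](Cl)(C(C)C)C(C)C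
Why: Imidazole-promoted silyl ether formation at a primary benzylic alcohol; TIPS is chosen because it should survive LDA, hot aqueous base, organometallic reagents and a silyl Lewis acid and leaves with fluoride at the end.

**Step 2**
Reactants: 2 [(4-bromo-2-chlorobenzyl)oxy]triisopropylsilane
Product: 4 6-bromo-2-chloro-3-[(triisopropylsilyloxy)methyl]benzoic acid, via aryllithium 3 (not isolated)
Conditions: LDA, THF, −78 °C; CO2; 1 M HCl
Reagents that add atoms: carbon dioxide, O=C=O
Why: Deprotonative ortho-lithiation and carboxylation: the C–H between Cl and Br is the most acidic ring position (as in 1-bromo-3-chlorobenzene), LDA does not exchange the halogens at −78 °C, and the doubly flanked aryllithium has no driving force for a halogen dance.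

**Step 3**
Reactants: 4 6-bromo-2-chloro-3-[(triisopropylsilyloxy)methyl]benzoic acid; 5 resorcinol
Product: 7 7-chloro-3-hydroxy-8-[(triisopropylsilyloxy)methyl]-6H-benzo[c]chromen-6-one, via biaryl hydroxy acid 6 (not isolated)
Conditions: 5 (2 equiv), NaOH (2 equiv), CuSO4 (10 mol %), H2O–dioxane, 100 °C; 1 M HCl
Reagents that add atoms: none
Why: Hurtley reaction: copper-catalysed, carboxylate-assisted C-arylation of the resorcinol anion at its unfunctionalised C4 (ortho to one oxygen, para to the other) should occur only at the ortho C–Br bond, the C–Cl bond being inert here, and the neighbouring phenol closes the lactone, which tells the 2'-oxygen from the 4'-oxygen.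

**Step 4**
Reactants: 7 7-chloro-3-hydroxy-8-[(triisopropylsilyloxy)methyl]-6H-benzo[c]chromen-6-one
Product: 8 7-chloro-3-(TIPSO)-8-[(TIPSO)methyl]-6H-benzo[c]chromen-6-one
Conditions: TIPSCl, imidazole, DMF, rt
Reagents that add atoms: triisopropylsilyl chloride, CC(C)[Si](Cl)(C(C)C)C(C)C
Why: Imidazole-promoted silylation of the only free hydroxyl group, a phenol.

**Step 5**
Reactants: 9 4-ethynylphenol
Product: 10 (4-ethynylphenoxy)triisopropylsilane
Conditions: TIPSCl, imidazole, CH2Cl2, 0 °C → rt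
Reagents that add atoms: triisopropylsilyl chloride, CC(C)[Si](Cl)(C(C)C)C(C)C
Why: Imidazole-promoted phenol silylation, which also stabilises the sensitive ethynylphenol.

**Step 6**
Reactants: 8 7-chloro-3-(TIPSO)-8-[(TIPSO)methyl]-6H-benzo[c]chromen-6-one; 10 (4-ethynylphenoxy)triisopropylsilane
Product: 11 3-(TIPSO)-8-[(TIPSO)methyl]-7-{[4-(TIPSO)phenyl]ethynyl}-6H-benzo[c]chromen-6-one
Conditions: PdCl2(MeCN)2 (3 mol %), XPhos (9 mol %), Cs2CO3, MeCN (dry), 85 °C
Reagents that add atoms: none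
Why: Copper-free Sonogashira coupling of an aryl chloride with a bulky dialkylbiarylphosphine ligand; the C–Cl bond is activated by the ortho lactone carbonyl group, and the lactone and TIPS ethers should tolerate anhydrous carbonate.

**Step 7**
Reactants: 11 3-(TIPSO)-8-[(TIPSO)methyl]-7-{[4-(TIPSO)phenyl]ethynyl}-6H-benzo[c]chromen-6-one; 12 (4-bromophenoxy)triisopropylsilane
Product: 14 {2'-hydroxy-4'-(TIPSO)-4-[(TIPSO)methyl]-3-{[4-(TIPSO)phenyl]ethynyl}biphenyl-2-yl}[4-(TIPSO)phenyl]methanone, via aryllithium 13 (not isolated)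
Conditions: 12, n-BuLi, THF, −78 °C; then 11, −78 °C; AcOH
Reagents that add atoms: none
Why: Halogen–lithium exchange followed by nucleophilic acyl substitution on an aryl ester: the aryloxide is expelled, and the doubly ortho-substituted, donor-conjugated ketone phenoxide so formed is far less electrophilic than the flat lactone, so addition should stop after one equivalent at −78 °C.

**Step 8**
Reactants: 14 {2'-hydroxy-4'-(TIPSO)-4-[(TIPSO)methyl]-3-{[4-(TIPSO)phenyl]ethynyl}biphenyl-2-yl}[4-(TIPSO)phenyl]methanone; 15 ethynylmagnesium bromide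
Product: 17 6-ethynyl-3-(TIPSO)-8-[(TIPSO)methyl]-6-[4-(TIPSO)phenyl]-7-{[4-(TIPSO)phenyl]ethynyl}-6H-benzo[c]chromene (racemic), via propargylic diol 16 (not isolated)
Conditions: 15 (4 equiv), LaCl3·2LiCl (30 mol %), THF, 0 °C → rt; aq NH4Cl; crude, PPTS (10 mol %), 4 Å MS, CH2Cl2, rt
Reagents that add atoms: none
Why: Lanthanum-promoted 1,2-addition of the smallest carbon nucleophile to the hindered ketone (the first equivalent deprotonates the phenol), then acid-catalysed cyclodehydration of the 2'-hydroxybiaryl carbinol to the 6H-benzo[c]chromene, the sequence known from lactone-to-6,6-disubstituted benzochromene conversions in cannabinol chemistry; C6 forms racemic and is erased in step 9.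

**Step 9**
Reactants: 17 6-ethynyl-3-(TIPSO)-8-[(TIPSO)methyl]-6-[4-(TIPSO)phenyl]-7-{[4-(TIPSO)phenyl]ethynyl}-6H-benzo[c]chromene; 18 Danishefsky's diene, (E)-1-methoxy-3-(trimethylsilyloxy)buta-1,3-diene
Product: 20 tetra-O-TIPS selaginellin F, via methoxy silyl dienol ether adduct 19 (not isolated)
Conditions: 18 (2.5 equiv), TMSNTf2 (10 mol %), CH2Cl2, −78 → 0 °C; aq NaHCO3
Reagents that add atoms: none
Why: Proposed new method: the silyl cation binds the pyran oxygen of 17 and the C6–O bond ionises, since C6 is benzhydrylic, propargylic and para-conjugated with a silyloxy group; the cation is an O-silylated alkynyl p-quinone methide, the phenylogue of a Lewis acid-activated terminal ynone, and its ethynyl group is the 2π partner. The nucleophilic CH2 terminus of 18 bonds to the terminal alkyne carbon and the central carbon of the allene so formed closes on the methoxy-oxocarbenium carbon within the ion pair, a formal, strongly asynchronous [4+2] cycloaddition (if stepwise, a 6-exo-trig cation–π closure that regenerates the diarylcarbenium ion); proton loss gives 19, and loss of MeOSiMe3 gives the dienone ring directly at the quinone methide oxidation level, frees the 2'-OH and returns the silyl cation. The closest known reaction types are the Diels–Alder/aromatisation of terminal aryl ynones with Danishefsky's diene to 4-hydroxyaryl ketones, the ionic Diels–Alder reaction of allyl cations, and the γ-selective capture of 1,1-diarylpropargyl cations by silyl enol ethers. No stereocentre has to be controlled, because C6 of 17 becomes trigonal and the C–OMe centre of 19 is lost. Regioselectivity (oxygen para to C4) follows from the polarity match of the diene terminus with the cationic alkyne terminus, and γ- over α-attack is secured because α-attack would build a quaternary centre at the doubly ortho-flanked C6. Chemoselectivity is secured because the internal diarylalkyne is not conjugated with the cation and is ignored by the electron-rich diene, while low temperature and a non-nucleophilic counter-ion should keep an open-chain allenyl ketone, a benzannulated enyne-allene prone to Schmittel or Myers–Saito cyclisation, from accumulating.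

**Step 10**
Reactants: 20 tetra-O-TIPS selaginellin F
Product: 21 selaginellin F
Conditions: TBAF/AcOH (1:1, 6 equiv), THF, 0 °C → rt; pH 6 phosphate buffer
Reagents that add atoms: none
Why: Fluoride-induced desilylation of three aryl and one alkyl TIPS ether; the acetic acid buffer keeps alkoxide and phenoxide concentrations low, so neither the quinone methide nor the ortho-alkynylbenzyl alcohol (5-exo-dig hydroalkoxylation) should be attacked.

**Compound list**

1 | (4-bromo-2-chlorophenyl)methanol | OCc1ccc(Br)cc1Cl | starting material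
2 | [(4-bromo-2-chlorobenzyl)oxy]triisopropylsilane | CC(C)[Si](OCc1ccc(Br)cc1Cl)(C(C)C)C(C)C | intermediate
3 | 6-bromo-2-chloro-3-[(TIPSO)methyl]phenyllithium (not isolated) | [Li]c1c(Br)ccc(CO[Si](C(C)C)(C(C)C)C(C)C)c1Cl | intermediate
4 | 6-bromo-2-chloro-3-[(triisopropylsilyloxy)methyl]benzoic acid | OC(=O)c1c(Br)ccc(CO[Si](C(C)C)(C(C)C)C(C)C)c1Cl | intermediate
5 | resorcinol (benzene-1,3-diol) | Oc1cccc(O)c1 | starting material
6 | 3-chloro-2',4'-dihydroxy-4-[(TIPSO)methyl]biphenyl-2-carboxylic acid (not isolated) | OC(=O)c1c(-c2ccc(O)cc2O)ccc(CO[Si](C(C)C)(C(C)C)C(C)C)c1Cl | intermediate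
7 | 7-chloro-3-hydroxy-8-[(TIPSO)methyl]-6H-benzo[c]chromen-6-one | O=C1Oc2cc(O)ccc2-c2ccc(CO[Si](C(C)C)(C(C)C)C(C)C)c(Cl)c12 | intermediate
8 | 7-chloro-3-(TIPSO)-8-[(TIPSO)methyl]-6H-benzo[c]chromen-6-one | O=C1Oc2cc(O[Si](C(C)C)(C(C)C)C(C)C)ccc2-c2ccc(CO[Si](C(C)C)(C(C)C)C(C)C)c(Cl)c12 | intermediate
9 | 4-ethynylphenol | Oc1ccc(C#C)cc1 | starting material
10 | (4-ethynylphenoxy)triisopropylsilane | C#Cc1ccc(O[Si](C(C)C)(C(C)C)C(C)C)cc1 | intermediate
11 | 3-(TIPSO)-8-[(TIPSO)methyl]-7-{[4-(TIPSO)phenyl]ethynyl}-6H-benzo[c]chromen-6-one | O=C1Oc2cc(O[Si](C(C)C)(C(C)C)C(C)C)ccc2-c2ccc(CO[Si](C(C)C)(C(C)C)C(C)C)c(C#Cc3ccc(O[Si](C(C)C)(C(C)C)C(C)C)cc3)c12 | intermediate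
12 | (4-bromophenoxy)triisopropylsilane | Brc1ccc(O[Si](C(C)C)(C(C)C)C(C)C)cc1 | starting material
13 | 4-(TIPSO)phenyllithium (not isolated) | [Li]c1ccc(O[Si](C(C)C)(C(C)C)C(C)C)cc1 | intermediate
14 | {2'-hydroxy-4'-(TIPSO)-4-[(TIPSO)methyl]-3-{[4-(TIPSO)phenyl]ethynyl}biphenyl-2-yl}[4-(TIPSO)phenyl]methanone | O=C(c1ccc(O[Si](C(C)C)(C(C)C)C(C)C)cc1)c1c(-c2ccc(O[Si](C(C)C)(C(C)C)C(C)C)cc2O)ccc(CO[Si](C(C)C)(C(C)C)C(C)C)c1C#Cc1ccc(O[Si](C(C)C)(C(C)C)C(C)C)cc1 | intermediate
15 | ethynylmagnesium bromide (solution in THF) | C#C[Mg]Br | starting material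
16 | 1-{2'-hydroxy-4'-(TIPSO)-4-[(TIPSO)methyl]-3-{[4-(TIPSO)phenyl]ethynyl}biphenyl-2-yl}-1-[4-(TIPSO)phenyl]prop-2-yn-1-ol, racemic (not isolated) | C#CC(O)(c1ccc(O[Si](C(C)C)(C(C)C)C(C)C)cc1)c1c(-c2ccc(O[Si](C(C)C)(C(C)C)C(C)C)cc2O)ccc(CO[Si](C(C)C)(C(C)C)C(C)C)c1C#Cc1ccc(O[Si](C(C)C)(C(C)C)C(C)C)cc1 | intermediate
17 | 6-ethynyl-3-(TIPSO)-8-[(TIPSO)methyl]-6-[4-(TIPSO)phenyl]-7-{[4-(TIPSO)phenyl]ethynyl}-6H-benzo[c]chromene, racemic | C#CC1(c2ccc(O[Si](C(C)C)(C(C)C)C(C)C)cc2)Oc2cc(O[Si](C(C)C)(C(C)C)C(C)C)ccc2-c2ccc(CO[Si](C(C)C)(C(C)C)C(C)C)c(C#Cc3ccc(O[Si](C(C)C)(C(C)C)C(C)C)cc3)c12 | intermediate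
18 | Danishefsky's diene, (E)-1-methoxy-3-(trimethylsilyloxy)buta-1,3-diene | CO/C=C/C(=C)O[Si](C)(C)C | starting material
19 | 1:1 adduct: 3-methoxy-1-(trimethylsilyloxy)cyclohexa-1,5-diene bearing at C4 the diarylmethylidene group of 20, racemic, alkene geometry of no consequence (not isolated) | COC1C=C(O[Si](C)(C)C)C=CC1=C(c1ccc(O[Si](C(C)C)(C(C)C)C(C)C)cc1)c1c(-c2ccc(O[Si](C(C)C)(C(C)C)C(C)C)cc2O)ccc(CO[Si](C(C)C)(C(C)C)C(C)C)c1C#Cc1ccc(O[Si](C(C)C)(C(C)C)C(C)C)cc1 | intermediate
20 | tetra-O-TIPS selaginellin F: 4-{{2'-hydroxy-4'-(TIPSO)-4-[(TIPSO)methyl]-3-{[4-(TIPSO)phenyl]ethynyl}biphenyl-2-yl}[4-(TIPSO)phenyl]methylidene}cyclohexa-2,5-dien-1-one | O=C1C=CC(=C(c2ccc(O[Si](C(C)C)(C(C)C)C(C)C)cc2)c2c(-c3ccc(O[Si](C(C)C)(C(C)C)C(C)C)cc3O)ccc(CO[Si](C(C)C)(C(C)C)C(C)C)c2C#Cc2ccc(O[Si](C(C)C)(C(C)C)C(C)C)cc2)C=C1 | intermediate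
21 | selaginellin F | O=C1C=CC(=C(c2ccc(O)cc2)c2c(-c3ccc(O)cc3O)ccc(CO)c2C#Cc2ccc(O)cc2)C=C1 | target

**Step count**

Total steps: 10.
Longest linear sequence: 9 steps (1–4 and 6–10, from compound 1).

**Steps most likely to fail**

**Step 9.**
- What may go wrong: silyl transfer may release the open-chain allenyl ketone faster than the second C–C bond forms, and that enyne-allene may then be lost to diradical cyclisation. The diene may also be destroyed by the acid before the pyran ionises.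
- The fallback uses only known chemistry, still builds the same ring from the same four-carbon unit, sets out from lactone 11 and returns at 21.
- Commercial lithium (trimethylsilyl)acetylide (THF, −78 °C) opens 11 to the C-silylated ynone phenol F1.
- TIPSOTf/2,6-lutidine gives its 2'-O-TIPS ether F2.
- Buffered methanolysis (borax, MeOH–THF) gives the terminal ynone F3.
- A thermal Diels–Alder reaction with 18 (toluene, 80 °C) gives the cyclohexadiene cycloadduct F4.
- Dilute HCl in THF aromatises F4 to the 4-hydroxyphenyl ketone F5.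
- TIPSCl/imidazole gives the silyl ether F6, and addition of aryllithium 13 (THF, −78 → 0 °C) gives the triarylcarbinol F7.
- TBAF/AcOH followed by a trace of acid desilylates and dehydrates F7 to 21.

**Step 8.**
- What may go wrong: the crowded, donor-deactivated ketone phenoxide may resist addition. On prolonged warming the tertiary alkoxide may add to the neighbouring arylethynyl group.
- The fallback sets out from 14 and returns at 17. It raises the electrophilicity of C7 instead of the strength of the nucleophile.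
- TMSOTf (1 equiv, CH2Cl2, −40 °C) converts the hemiketal form of 14 into the 6-aryldibenzo[b,d]pyrylium triflate F8.
- F8 takes up 15 at the carbon next to oxygen at −78 °C. This is the known addition of Grignard reagents to benzopyrylium salts, and it gives 17 directly.

**Step 6.**
- What may go wrong: transfer of the alkyne to the crowded arylpalladium intermediate may be slow. Alkyne oligomerisation and base-induced loss of a phenolic silyl group may then take over.
- The fallback sets out from 8 and 10 and returns at 11. It replaces base-mediated alkyne activation by a Negishi alkynylation.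
- Compound 10 is deprotonated with n-BuLi to the lithium acetylide F9 and transmetalated with ZnCl2 to the alkynylzinc chloride F10.
- F10 is coupled with 8 under a Pd–NHC catalyst (Pd-PEPPSI-IPent, THF–NMP, 60 °C) in the absence of any carbonate base.

**Further compounds**

F1 | step 9 | 1-{2'-hydroxy-4'-(TIPSO)-4-[(TIPSO)methyl]-3-{[4-(TIPSO)phenyl]ethynyl}biphenyl-2-yl}-3-(trimethylsilyl)prop-2-yn-1-one | C[Si](C)(C)C#CC(=O)c1c(-c2ccc(O[Si](C(C)C)(C(C)C)C(C)C)cc2O)ccc(CO[Si](C(C)C)(C(C)C)C(C)C)c1C#Cc1ccc(O[Si](C(C)C)(C(C)C)C(C)C)cc1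
F2 | step 9 | 2'-O-TIPS ether of F1 | C[Si](C)(C)C#CC(=O)c1c(-c2ccc(O[Si](C(C)C)(C(C)C)C(C)C)cc2O[Si](C(C)C)(C(C)C)C(C)C)ccc(CO[Si](C(C)C)(C(C)C)C(C)C)c1C#Cc1ccc(O[Si](C(C)C)(C(C)C)C(C)C)cc1
F3 | step 9 | 1-{2',4'-bis(TIPSO)-4-[(TIPSO)methyl]-3-{[4-(TIPSO)phenyl]ethynyl}biphenyl-2-yl}prop-2-yn-1-one | C#CC(=O)c1c(-c2ccc(O[Si](C(C)C)(C(C)C)C(C)C)cc2O[Si](C(C)C)(C(C)C)C(C)C)ccc(CO[Si](C(C)C)(C(C)C)C(C)C)c1C#Cc1ccc(O[Si](C(C)C)(C(C)C)C(C)C)cc1
F4 | step 9 | [6-methoxy-4-(trimethylsilyloxy)cyclohexa-1,4-dien-1-yl] aryl ketone cycloadduct, racemic | COC1C=C(O[Si](C)(C)C)CC=C1C(=O)c1c(-c2ccc(O[Si](C(C)C)(C(C)C)C(C)C)cc2O[Si](C(C)C)(C(C)C)C(C)C)ccc(CO[Si](C(C)C)(C(C)C)C(C)C)c1C#Cc1ccc(O[Si](C(C)C)(C(C)C)C(C)C)cc1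
F5 | step 9 | {2',4'-bis(TIPSO)-4-[(TIPSO)methyl]-3-{[4-(TIPSO)phenyl]ethynyl}biphenyl-2-yl}(4-hydroxyphenyl)methanone | O=C(c1ccc(O)cc1)c1c(-c2ccc(O[Si](C(C)C)(C(C)C)C(C)C)cc2O[Si](C(C)C)(C(C)C)C(C)C)ccc(CO[Si](C(C)C)(C(C)C)C(C)C)c1C#Cc1ccc(O[Si](C(C)C)(C(C)C)C(C)C)cc1
F6 | step 9 | O-TIPS ether of F5 | O=C(c1ccc(O[Si](C(C)C)(C(C)C)C(C)C)cc1)c1c(-c2ccc(O[Si](C(C)C)(C(C)C)C(C)C)cc2O[Si](C(C)C)(C(C)C)C(C)C)ccc(CO[Si](C(C)C)(C(C)C)C(C)C)c1C#Cc1ccc(O[Si](C(C)C)(C(C)C)C(C)C)cc1
F7 | step 9 | {2',4'-bis(TIPSO)-4-[(TIPSO)methyl]-3-{[4-(TIPSO)phenyl]ethynyl}biphenyl-2-yl}bis[4-(TIPSO)phenyl]methanol | OC(c1ccc(O[Si](C(C)C)(C(C)C)C(C)C)cc1)(c1ccc(O[Si](C(C)C)(C(C)C)C(C)C)cc1)c1c(-c2ccc(O[Si](C(C)C)(C(C)C)C(C)C)cc2O[Si](C(C)C)(C(C)C)C(C)C)ccc(CO[Si](C(C)C)(C(C)C)C(C)C)c1C#Cc1ccc(O[Si](C(C)C)(C(C)C)C(C)C)cc1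
F8 | step 8 | 3-(TIPSO)-8-[(TIPSO)methyl]-6-[4-(TIPSO)phenyl]-7-{[4-(TIPSO)phenyl]ethynyl}dibenzo[b,d]pyrylium triflate | c1(-c2ccc(O[Si](C(C)C)(C(C)C)C(C)C)cc2)[o+]c2cc(O[Si](C(C)C)(C(C)C)C(C)C)ccc2c2ccc(CO[Si](C(C)C)(C(C)C)C(C)C)c(C#Cc3ccc(O[Si](C(C)C)(C(C)C)C(C)C)cc3)c12.[O-]S(=O)(=O)C(F)(F)F
F9 | step 6 | lithium [4-(TIPSO)phenyl]acetylide | [Li]C#Cc1ccc(O[Si](C(C)C)(C(C)C)C(C)C)cc1
F10 | step 6 | {[4-(TIPSO)phenyl]ethynyl}zinc chloride | Cl[Zn]C#Cc1ccc(O[Si](C(C)C)(C(C)C)C(C)C)cc1
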